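A direct plan would build the brominated butenolide first and oxidise the side chain last: acetoacetic ester alkylation would give 2-butyl-4-oxopentanoic acid A1; threefold bromination and cyclodehydration in hot concentrated mineral acid would give 4-bromo-3-butyl-5-(dibromomethylene)furan-2(5H)-one A2; radical bromination at C1′ would give the racemic 4-bromo-3-(1-bromobutyl)-5-(dibromomethylene)furan-2(5H)-one A3; an enantioconvergent copper-catalysed radical hydroxylation of A3 would end the route.
Weak point 1, the brominative cyclodehydration of A1: the positions of the three bromines would be left to enolisation rates under forcing acid, so bromomethylene and dibromomethylene congeners would have to be separated.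
Weak point 2, the radical bromination of A2 at C1′: it would create the only stereocentre as a racemate and would compete with abstraction at C2′ and with bromine-atom addition to the dienone.
Weak point 3, the closing hydroxylation of A3: it would be without precedent for an oxygen nucleophile on a polybrominated butenolide, would have to spare three vinylic C–Br bonds and a base-labile enol lactone, and a shortfall in ee at the last step could not be corrected.

**Retrosynthetic overview**
- Key disconnection: the exocyclic C5=CBr2 bond of the enol lactone. A Ramirez dibromo-olefination of one carbonyl of a bromomaleic anhydride installs the exocyclic carbon and two bromines at once; the C4–Br and the bulk at C3 tell the two carbonyls apart.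
- The five-membered ring (O1, C2–C5) is never closed. It is the ring of 3,4-dibromofuran, one bromine of which ends as C4–Br; singlet-oxygen oxidation turns the furan into the anhydride.
- C1′ is set at the start by asymmetric transfer hydrogenation of a 3-furyl propyl ketone; the C3–C1′ bond comes from bromine–lithium exchange and Weinreb acylation.
- Avoided by design: no polybromination or cyclodehydration in strong acid, no radical bromination, and no stereocentre formed or corrected at the end.

Key step: step 5

Remark on the chemistry: the preference of phosphorus ylides for the carbonyl next to the heteroatom-bearing carbon of an unsymmetrical maleic anhydride is assumed to hold for the bromo anhydride. The CIP order at C1′ (O > ring carbon > propyl > H) is the same in every intermediate, so (R) in the furan series is (R) in the target.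

**Step 1**
Reactants: 1 3,4-dibromofuran; 2 N-methoxy-N-methylbutanamide
Product: 4 1-(4-bromofuran-3-yl)butan-1-one, via 3-bromo-4-lithiofuran 3 (not isolated)
Conditions: n-BuLi (1.0 equiv), Et2O, −78 °C; then 2, −78 to 0 °C; aq. HCl
Reagents that add atoms: none
Why: Bromine–lithium exchange on one of the two equivalent C–Br bonds is fast at −78 °C and the lithiofuran is acylated once by the Weinreb amide (Weinreb ketone synthesis), whose chelated adduct blocks over-addition; the remaining bromine becomes the C4–Br of the target.

**Step 2**
Reactants: 4 1-(4-bromofuran-3-yl)butan-1-one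
Product: 5 (1R)-1-(4-bromofuran-3-yl)butan-1-ol
Conditions: RuCl[(R,R)-TsDPEN](p-cymene) (1 mol%), HCO2H/Et3N (5:2), 30 °C
Reagents that add atoms: none
Why: Noyori–Ikariya asymmetric transfer hydrogenation of an aryl alkyl ketone, in which the ruthenium hydride tells the flat bromofuryl group (CH–π contact with the cymene ligand) from the propyl chain and should give the (R)-carbinol, by analogy with acetophenone giving (R)-1-phenylethanol with the same catalyst enantiomer; this sets the only stereocentre.

**Step 3**
Reactants: 5 (1R)-1-(4-bromofuran-3-yl)butan-1-ol
Product: 6 tert-butyl{[(1R)-1-(4-bromofuran-3-yl)butyl]oxy}dimethylsilane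
Conditions: TBSCl, imidazole, DMF, rt
Reagents that add atoms: tert-butyldimethylsilyl chloride (CC(C)(C)[Si](C)(C)Cl)
Why: Standard imidazole-promoted silylation of a secondary alcohol, which shields the hydroxyl from the bromophosphonium chemistry of step 5 and does not touch the stereocentre.

**Step 4**
Reactants: 6 tert-butyl{[(1R)-1-(4-bromofuran-3-yl)butyl]oxy}dimethylsilane
Product: 10 3-bromo-4-[(1R)-1-{[tert-butyl(dimethyl)silyl]oxy}butyl]furan-2,5-dione, via furan endoperoxide 7 (not isolated), via hydroxybutenolide 8 (not isolated), via isomeric hydroxybutenolide 9 (not isolated)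
Conditions: O2, tetraphenylporphyrin (cat.), hν (visible), i-Pr2NEt, CH2Cl2, −78 °C; silica plug; then pyridinium chlorochromate [C5H5NH][CrO3Cl], 4 Å MS, CH2Cl2, rt
Reagents that add atoms: oxygen (O=O)
Why: [4+2] cycloaddition of singlet oxygen to the furan gives the 2,5-endoperoxide, base-induced Kornblum–DeLaMare fragmentation gives the γ-hydroxybutenolides, and chromate oxidation of the hemiacylal carbon gives the maleic anhydride; both regioisomeric hydroxybutenolides converge on the same anhydride, and the amine is removed before the anhydride forms so that C1′ is not epimerised.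

**Step 5**
Reactants: 10 3-bromo-4-[(1R)-1-{[tert-butyl(dimethyl)silyl]oxy}butyl]furan-2,5-dione
Product: 11 4-bromo-3-[(1R)-1-{[tert-butyl(dimethyl)silyl]oxy}butyl]-5-(dibromomethylidene)furan-2(5H)-one
Conditions: CBr4 (2 equiv), PPh3 (2 equiv), Zn (2 equiv), CH2Cl2, rt, 24 h; then 10, 0 °C to rt
Reagents that add atoms: carbon tetrabromide (BrC(Br)(Br)Br)
Why: The ylide Ph3P=CBr2, pre-formed from CBr4, PPh3 and Zn so that neither free phosphine nor Ph3PBr2 remains, adds to the C5 carbonyl of 10 and the oxaphosphetane collapses with loss of Ph3PO, turning the acyl C5–O1 unit into the C5(=CBr2)–O1 enol lactone (Ramirez dibromo-olefination, a Wittig-type reaction). The closest known reaction type is the Ramirez dibromomethylenation of cyclic anhydrides such as phthalic and maleic anhydride, together with the Wittig olefination of alkoxy-substituted maleic anhydrides at the carbonyl next to the heteroatom-bearing carbon. No ring is closed: the five-membered ring is carried over from the furan, only the exocyclic C5=C bond is formed, and the symmetric CBr2 terminus leaves no alkene geometry to control. No stereocentre is formed, and the C1′ centre, whose hydrogen is vinylogous to the C5 carbonyl in 10, is safe because the medium holds no amine base. The step needs site selectivity for C5 (next to C4–Br) over C2 (next to C3 with its branched silyloxybutyl group); three effects point the same way, namely the inductive pull of bromine on the adjacent carbonyl, the lone-pair donation of bromine through C4=C3 that makes C2=O a less electrophilic vinylogous acyl bromide, and the steric shielding of C2. It also needs 1,2-addition to win over addition–elimination at C4, which the low temperature, the absence of free PPh3 and the full substitution of C3=C4 should favour.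

**Step 6**
Reactants: 11 4-bromo-3-[(1R)-1-{[tert-butyl(dimethyl)silyl]oxy}butyl]-5-(dibromomethylidene)furan-2(5H)-one
Product: 12 4-bromo-5-(dibromomethylidene)-3-[(1R)-1-hydroxybutyl]furan-2(5H)-one
Conditions: HF·pyridine, THF, 0 °C to rt
Reagents that add atoms: none
Why: Fluoride-driven cleavage of the silyl ether under mildly acidic conditions, which the acid-stable tribromo enol lactone should tolerate, whereas basic fluoride sources are avoided; the C1′–O bond is not broken, so the configuration is kept.

**Compound list**
1 | 3,4-dibromofuran | Brc1cocc1Br | starting material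
2 | N-methoxy-N-methylbutanamide | CCCC(=O)N(C)OC | starting material
3 | 3-bromo-4-lithiofuran | [Li]c1cocc1Br | intermediate
4 | 1-(4-bromofuran-3-yl)butan-1-one | CCCC(=O)c1cocc1Br | intermediate
5 | (1R)-1-(4-bromofuran-3-yl)butan-1-ol | CCC[C@@H](O)c1cocc1Br | intermediate
6 | tert-butyl{[(1R)-1-(4-bromofuran-3-yl)butyl]oxy}dimethylsilane | CCC[C@@H](O[Si](C)(C)C(C)(C)C)c1cocc1Br | intermediate
7 | 5-bromo-6-[(1R)-1-{[tert-butyl(dimethyl)silyl]oxy}butyl]-2,3,7-trioxabicyclo[2.2.1]hept-5-ene (bridgehead epimers) | CCC[C@@H](O[Si](C)(C)C(C)(C)C)C1=C(Br)C2OOC1O2 | intermediate
8 | 3-bromo-4-[(1R)-1-{[tert-butyl(dimethyl)silyl]oxy}butyl]-5-hydroxyfuran-2(5H)-one (C5 epimers) | CCC[C@@H](O[Si](C)(C)C(C)(C)C)C1=C(Br)C(=O)OC1O | intermediate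
9 | 4-bromo-3-[(1R)-1-{[tert-butyl(dimethyl)silyl]oxy}butyl]-5-hydroxyfuran-2(5H)-one (C5 epimers) | CCC[C@@H](O[Si](C)(C)C(C)(C)C)C1=C(Br)C(O)OC1=O | intermediate
10 | 3-bromo-4-[(1R)-1-{[tert-butyl(dimethyl)silyl]oxy}butyl]furan-2,5-dione | CCC[C@@H](O[Si](C)(C)C(C)(C)C)C1=C(Br)C(=O)OC1=O | intermediate
11 | 4-bromo-3-[(1R)-1-{[tert-butyl(dimethyl)silyl]oxy}butyl]-5-(dibromomethylidene)furan-2(5H)-one | CCC[C@@H](O[Si](C)(C)C(C)(C)C)C1=C(Br)C(=C(Br)Br)OC1=O | intermediate
12 | 4-bromo-5-(dibromomethylidene)-3-[(1R)-1-hydroxybutyl]furan-2(5H)-one | CCC[C@@H](O)C1=C(Br)C(=C(Br)Br)OC1=O | target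

Total step count: 6. Longest linear sequence: 6 steps, from 3,4-dibromofuran.

**Steps most likely to fail**

Step 5 (dibromo-olefination of the anhydride). The ylide may be consumed by addition–elimination at C4 with loss of bromide, the adduct on the hindered, electron-poor carbonyl may fail to collapse, or the two carbonyls may not be told apart cleanly. The fallback replaces the olefination by addition and dehydration and sets out from anhydride 10. Pre-formed LiCHBr2 (CH2Br2 in excess over LiN(i-Pr)2, THF, −95 °C) is a small, hard nucleophile that should attack the more electrophilic C5 carbonyl under kinetic control. After acidic work-up it would give 4-bromo-5-(dibromomethyl)-5-hydroxy-3-[(1R)-1-{[tert-butyl(dimethyl)silyl]oxy}butyl]furan-2(5H)-one F1. Acylation of the tertiary hydroxyl and elimination (trifluoroacetic anhydride, pyridine, CH2Cl2, 0 °C) would then give silyl ether 11, where the route is rejoined.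

Step 4 (furan to anhydride). Singlet oxygen may add sluggishly to the bromine-deactivated furan, or the endoperoxide may fragment by ring cleavage before the base-induced rearrangement. The fallback uses a two-electron anodic dearomatisation instead of a cycloaddition and sets out from furan 6. Anodic 2,5-dimethoxylation (graphite anode, NaBr, MeOH, −10 °C, undivided cell) would give tert-butyl{[(1R)-1-(4-bromo-2,5-dimethoxy-2,5-dihydrofuran-3-yl)butyl]oxy}dimethylsilane F2 as a diastereomer mixture. Jones oxidation (CrO3, dilute H2SO4, acetone, 0 °C) would unmask both acetal carbons and oxidise them to the acid level, returning the route to anhydride 10.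

Step 2 (asymmetric transfer hydrogenation). Facial discrimination in the hydride transfer may be eroded, because the neighbouring bromine twists the furyl ring and the propyl chain is not small, leaving insufficient ee. The fallback sets the stereocentre by C–C instead of C–H bond formation and sets out from 3,4-dibromofuran 1 via lithiofuran 3. Transmetalation of 3 with BuZnCl (from ZnCl2 and n-BuLi) would give butyl(4-bromofuran-3-yl)zinc F3. Its amino-alcohol-catalysed addition to butanal would give alcohol 5 directly, where the route is rejoined. The conditions would be (−)-MIB [(2S)-3-exo-morpholinoisoborneol, 5 mol%] in toluene/hexane at 0 °C, with N,N,N′,N′-tetraethylethylenediamine to bind LiCl. The ligand enantiomer is the one that delivers the furyl group to the Si face of the aldehyde, by analogy with dialkylzinc additions.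

**Further compounds**
F1 | step 5 | 4-bromo-5-(dibromomethyl)-5-hydroxy-3-[(1R)-1-{[tert-butyl(dimethyl)silyl]oxy}butyl]furan-2(5H)-one (C5 epimers) | CCC[C@@H](O[Si](C)(C)C(C)(C)C)C1=C(Br)C(O)(C(Br)Br)OC1=O
F2 | step 4 | tert-butyl{[(1R)-1-(4-bromo-2,5-dimethoxy-2,5-dihydrofuran-3-yl)butyl]oxy}dimethylsilane (diastereomer mixture) | CCC[C@@H](O[Si](C)(C)C(C)(C)C)C1=C(Br)C(OC)OC1OC
F3 | step 2 | butyl(4-bromofuran-3-yl)zinc | CCCC[Zn]c1cocc1Br
A1 | direct plan | 2-butyl-4-oxopentanoic acid (racemic) | CCCCC(CC(C)=O)C(O)=O
A2 | direct plan | 4-bromo-3-butyl-5-(dibromomethylene)furan-2(5H)-one | CCCCC1=C(Br)C(=C(Br)Br)OC1=O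
A3 | direct plan | 4-bromo-3-(1-bromobutyl)-5-(dibromomethylene)furan-2(5H)-one (racemic) | CCCC(Br)C1=C(Br)C(=C(Br)Br)OC1=O
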